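**Plan**

- The retrosynthesis first cuts the depside ester bond between the ring A carbonyl and O–C4' of ring B, giving a 2-O-benzyl ring A acid and a ring B phenol held as its benzyl ester.
- Ring B is then cut at four ring bonds (C1'–C6', C1'–C2', C3'–C4', C4'–C5') back to a benzyl 2-diazo-3-oxo-4-enoate and methoxyacetylene. The enabling feature is the ring B pattern: carboxyl at C1', methyl ether at C2', an oxygen at C4' that must stay free, and propyl at C6'. A vinylketene and an alkoxyalkyne deliver exactly this pattern, with the C4' hydroxyl free.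
- Ring A keeps the olivetol skeleton: C1 is formylated, O4 methylated, O2 benzylated and the aldehyde oxidised.
- Forward order: diazo keto ester (steps 1–3) and methoxyacetylene (step 4) give ring B (step 5); ring A acid (steps 6–9); esterification (step 10); removal of both benzyl groups (step 11).
- The target has no stereocentre. Only regiochemistry is at stake, set by ketene polarity in ring B and by hydrogen bonding of the ortho hydroxyl in ring A.

Key step: step 5

Remark on the chemistry: methoxyacetylene is assumed not to be purchasable and is made and used as a cold solution. Locants C1–C6 (ring A) and C1'–C6' (ring B) start at the ring carbon that bears the carbonyl group.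

**Route**

Step 1
Reactants: 1 2-propylacrylic acid
Product: 2 2-propylacryloyl chloride (2-methylidenepentanoyl chloride)
Conditions: (COCl)2 (1.2 equiv), DMF (cat.), CH2Cl2, 0 °C → rt; concentrate cold, use crude
Reagents that add atoms: oxalyl chloride, O=C(Cl)C(=O)Cl
Why: Acid chloride formation with oxalyl chloride and catalytic DMF is neutral and cold enough to leave the 1,1-disubstituted alkene untouched.

Step 2
Reactants: 2 2-propylacryloyl chloride; 3 monobenzyl malonate
Product: 5 benzyl 4-methylidene-3-oxoheptanoate, via acylmalonic half ester 4 (not isolated)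
Conditions: 3 (1.5 equiv), MgCl2 (1.5 equiv), Et3N (3 equiv), MeCN, 0 °C → rt; add 2, 0 °C → rt; 1 M HCl, 0 °C
Reagents that add atoms: none
Why: C-acylation of the chelated magnesium enolate of a malonic half ester (Masamune–Brooks type β-keto ester synthesis), followed by loss of CO2 on acidification, gives the β-keto ester, while the α-propyl group and the cold, weakly basic medium restrain conjugate addition to the enone.

Step 3
Reactants: 5 benzyl 4-methylidene-3-oxoheptanoate
Product: 6 benzyl 2-diazo-4-methylidene-3-oxoheptanoate
Conditions: p-ABSA (1.1 equiv), Et3N (1.2 equiv), MeCN, 0 °C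
Reagents that add atoms: 4-acetamidobenzenesulfonyl azide (p-ABSA), CC(=O)Nc1ccc(cc1)S(=O)(=O)N=[N+]=[N-]
Why: Regitz diazo transfer to a doubly activated methylene is fast with a sulfonyl azide and a mild amine base, and 2-diazo-3-oxo-4-enoates are an isolable compound class.

Step 4
Reactants: 7 chloroacetaldehyde dimethyl acetal
Product: 10 methoxyacetylene, via 1-chloro-2-methoxyethene 8 (not isolated), via sodium methoxyacetylide 9 (not isolated)
Conditions: NaNH2 (3.2 equiv), liq. NH3, −33 °C; evaporate NH3; cold sat. aq NaCl, −20 °C; distil into cold ClCH2CH2Cl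
Reagents that add atoms: none
Why: Two successive base-induced eliminations (methanol, then HCl) with NaNH2 in liquid NH3 are the standard route to 1-alkoxyalkynes, and the product is held as its sodium acetylide until the aqueous quench.

Step 5
Reactants: 6 benzyl 2-diazo-4-methylidene-3-oxoheptanoate; 10 methoxyacetylene
Product: 15 benzyl 4-hydroxy-2-methoxy-6-propylbenzoate, via vinylketene 11 (not isolated), via cyclobutenone 12 (not isolated), via dienylketene 13 (not isolated), via cyclohexadienone 14 (not isolated)
Conditions: hν (300 nm), 10 (3 equiv), degassed ClCH2CH2Cl (0.05 M), sealed quartz tube, 10 °C; then 80 °C, dark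
Reagents that add atoms: none
Why: Proposed new method: light expels N2 from 6 and the pent-1-en-2-yl group migrates from the ketone carbon to the diazo carbon (Wolff rearrangement), forming the C1'–C6' bond in vinylketene 11; the nucleophilic CH terminus of ynol ether 10 then attacks the ketene carbonyl carbon (C3'–C4') and the methoxy-bearing carbon closes onto the ester-bearing carbon (C1'–C2') in a [2+2] cycloaddition to cyclobutenone 12. Heating opens 12 by a 4π electrocyclic step to the (2Z)-dienylketene 13, and ring B closes by a thermal disrotatory 6π electrocyclisation (C4'–C5') to dienone 14, which tautomerises irreversibly to phenol 15. The closest known reaction type is the photochemical (diazo ketone) variant of the Danheiser benzannulation with alkoxy- and siloxyalkynes; what is new is the ester on the diazo carbon, so that the ketene carbon of 11 carries a CO2Bn group. No stereocentre survives: the quaternary centre of 12 is erased on ring opening and the product is a planar arene. Three selectivities are needed: alkenyl rather than benzyloxy migration, which follows from the much higher migratory aptitude of the ketone substituent in diazo keto esters; the orientation of 10, which is fixed by ketene and ynol ether polarisation and puts the free hydroxyl at C4' and the methyl ether at C2'; and [2+2] rather than hetero-[4+2] addition through the ester carbonyl, which is helped by the weak heterodiene character of an alkoxycarbonyl group, cold photolysis and excess alkyne. The former ketone carbon ends as the free C4' phenol, so the two ring B oxygens never need to be told apart by protection.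

Step 6
Reactants: 16 olivetol (5-pentylbenzene-1,3-diol)
Product: 18 2,4-dihydroxy-6-pentylbenzaldehyde, via aryl iminium chloride 17 (not isolated)
Conditions: POCl3 (1.2 equiv), DMF, 0 °C → rt; then H2O, 50 °C
Reagents that add atoms: N,N-dimethylformamide, CN(C)C=O; water, O
Why: Vilsmeier–Haack formylation attacks the resorcinol position that is ortho to one hydroxyl and para to the other (next to the pentyl chain) in preference to the crowded position between the two hydroxyls.

Step 7
Reactants: 18 2,4-dihydroxy-6-pentylbenzaldehyde
Product: 19 2-hydroxy-4-methoxy-6-pentylbenzaldehyde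
Conditions: MeI (1.05 equiv), K2CO3 (1.1 equiv), acetone, rt
Reagents that add atoms: iodomethane (MeI), CI
Why: Williamson methylation with one equivalent of MeI takes the more acidic, non-chelated C4 hydroxyl, because the C2 hydroxyl is held in a hydrogen bond to the aldehyde.

Step 8
Reactants: 19 2-hydroxy-4-methoxy-6-pentylbenzaldehyde
Product: 20 2-(benzyloxy)-4-methoxy-6-pentylbenzaldehyde
Conditions: BnBr (1.3 equiv), K2CO3 (2 equiv), DMF, 60 °C
Reagents that add atoms: benzyl bromide (BnBr), BrCc1ccccc1
Why: Williamson benzylation of the remaining chelated phenol under more forcing conditions installs a group that leaves together with the ring B benzyl ester in the last step.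

Step 9
Reactants: 20 2-(benzyloxy)-4-methoxy-6-pentylbenzaldehyde
Product: 21 2-(benzyloxy)-4-methoxy-6-pentylbenzoic acid
Conditions: NaClO2 (3 equiv), NaH2PO4 (3 equiv), 2-methyl-2-butene (10 equiv), t-BuOH/H2O, rt
Reagents that add atoms: sodium chlorite (NaClO2), [Na+].[O-]Cl=O
Why: Pinnick oxidation converts the hindered, electron-rich aldehyde into the acid without touching the benzyl ether, with 2-methyl-2-butene trapping HOCl before it can chlorinate the ring.

Step 10
Reactants: 21 2-(benzyloxy)-4-methoxy-6-pentylbenzoic acid; 15 benzyl 4-hydroxy-2-methoxy-6-propylbenzoate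
Product: 23 benzyl 4-{[2-(benzyloxy)-4-methoxy-6-pentylbenzoyl]oxy}-2-methoxy-6-propylbenzoate, via mixed trifluoroacetic anhydride 22 (not isolated)
Conditions: (CF3CO)2O (3 equiv), toluene, rt
Reagents that add atoms: none
Why: The mixed trifluoroacetic anhydride of a 2,6-disubstituted, electron-rich benzoic acid ionises readily to an acylium-like species that acylates the unhindered C4' phenol, which is the standard depside esterification.

Step 11
Reactants: 23 benzyl 4-{[2-(benzyloxy)-4-methoxy-6-pentylbenzoyl]oxy}-2-methoxy-6-propylbenzoate
Product: 24 4-[(2-hydroxy-4-methoxy-6-pentylbenzoyl)oxy]-2-methoxy-6-propylbenzoic acid (target)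
Conditions: H2 (1 atm), 10% Pd/C, EtOAc, rt
Reagents that add atoms: none
Why: Hydrogenolysis over Pd/C cleaves the benzyl ether and the benzyl ester in one operation, while the aryl ester bond, the methyl ethers and the arenes are inert.

**Compound list**

1 | 2-propylacrylic acid (2-methylidenepentanoic acid) | C=C(CCC)C(=O)O | starting material
2 | 2-propylacryloyl chloride | C=C(CCC)C(=O)Cl | intermediate
3 | monobenzyl malonate (3-(benzyloxy)-3-oxopropanoic acid) | O=C(O)CC(=O)OCc1ccccc1 | starting material
4 | 2-[(benzyloxy)carbonyl]-4-methylidene-3-oxoheptanoic acid (racemic, present as its magnesium chelate) | C=C(CCC)C(=O)C(C(=O)O)C(=O)OCc1ccccc1 | intermediate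
5 | benzyl 4-methylidene-3-oxoheptanoate | C=C(CCC)C(=O)CC(=O)OCc1ccccc1 | intermediate
6 | benzyl 2-diazo-4-methylidene-3-oxoheptanoate | C=C(CCC)C(=O)C(=[N+]=[N-])C(=O)OCc1ccccc1 | intermediate
7 | chloroacetaldehyde dimethyl acetal (2-chloro-1,1-dimethoxyethane) | COC(CCl)OC | starting material
8 | 1-chloro-2-methoxyethene (E/Z mixture) | COC=CCl | intermediate
9 | sodium methoxyacetylide | [Na+].[C-]#COC | intermediate
10 | methoxyacetylene (methoxyethyne) | C#COC | intermediate
11 | benzyl 3-methylidene-2-(oxomethylidene)hexanoate (vinylketene) | C=C(CCC)C(=C=O)C(=O)OCc1ccccc1 | intermediate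
12 | benzyl 2-methoxy-4-oxo-1-(pent-1-en-2-yl)cyclobut-2-ene-1-carboxylate (racemic) | C=C(CCC)C1(C(=O)OCc2ccccc2)C(OC)=CC1=O | intermediate
13 | benzyl (2Z)-3-methoxy-5-oxo-2-(pent-1-en-2-yl)penta-2,4-dienoate (dienylketene) | C=C(CCC)/C(C(=O)OCc1ccccc1)=C(/OC)C=C=O | intermediate
14 | benzyl 6-methoxy-4-oxo-2-propylcyclohexa-1,5-diene-1-carboxylate | CCCC1=C(C(=O)OCc2ccccc2)C(OC)=CC(=O)C1 | intermediate
15 | benzyl 4-hydroxy-2-methoxy-6-propylbenzoate | CCCc1cc(O)cc(OC)c1C(=O)OCc1ccccc1 | intermediate
16 | olivetol (5-pentylbenzene-1,3-diol) | CCCCCc1cc(O)cc(O)c1 | starting material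
17 | N-[(2,4-dihydroxy-6-pentylphenyl)methylidene]-N-methylmethanaminium chloride | CCCCCc1cc(O)cc(O)c1C=[N+](C)C.[Cl-] | intermediate
18 | 2,4-dihydroxy-6-pentylbenzaldehyde | CCCCCc1cc(O)cc(O)c1C=O | intermediate
19 | 2-hydroxy-4-methoxy-6-pentylbenzaldehyde | CCCCCc1cc(OC)cc(O)c1C=O | intermediate
20 | 2-(benzyloxy)-4-methoxy-6-pentylbenzaldehyde | CCCCCc1cc(OC)cc(OCc2ccccc2)c1C=O | intermediate
21 | 2-(benzyloxy)-4-methoxy-6-pentylbenzoic acid | CCCCCc1cc(OC)cc(OCc2ccccc2)c1C(=O)O | intermediate
22 | 2-(benzyloxy)-4-methoxy-6-pentylbenzoic trifluoroacetic anhydride | CCCCCc1cc(OC)cc(OCc2ccccc2)c1C(=O)OC(=O)C(F)(F)F | intermediate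
23 | benzyl 4-{[2-(benzyloxy)-4-methoxy-6-pentylbenzoyl]oxy}-2-methoxy-6-propylbenzoate | CCCCCc1cc(OC)cc(OCc2ccccc2)c1C(=O)Oc1cc(CCC)c(C(=O)OCc2ccccc2)c(OC)c1 | intermediate
24 | 4-[(2-hydroxy-4-methoxy-6-pentylbenzoyl)oxy]-2-methoxy-6-propylbenzoic acid | CCCCCc1cc(OC)cc(O)c1C(=O)Oc1cc(CCC)c(C(=O)O)c(OC)c1 | target

**Count and risks**

Total step count: 11. Longest linear sequence: 6 steps (1, 2, 3, 5, 10, 11; the ring A branch 6, 7, 8, 9, 10, 11 is equally long).

Steps most likely to fail:

1. Step 5 (bears the label "Proposed new method:"). The ester-substituted vinylketene may be diverted before ring B forms: hetero-[4+2] addition of the ynol ether across the ketene and the ester carbonyl to a pyranone, ketene dimerisation, or photodecomposition of the diazo compound without clean alkenyl migration. The fallback builds ring B by classical, known condensation chemistry and tells the two oxygens apart by hydrogen bonding. It sets out from monobenzyl malonate 3 and returns at depside 23.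
   - Compound 3 would be condensed with butanal in a decarboxylative Knoevenagel–Doebner reaction (DMAP cat., DMF, rt) to benzyl (E)-hex-2-enoate F1.
   - Michael addition of benzyl acetoacetate to F1 and Claisen ring closure (NaOBn, BnOH/toluene, heat) should give benzyl 2,4-dioxo-6-propylcyclohexane-1-carboxylate F2 (racemic, largely enolised).
   - Bromination and dehydrobromination of F2 (Br2, DMF, 0 °C then 80 °C) should aromatise it to benzyl 2,4-dihydroxy-6-propylbenzoate F3.
   - The non-chelated C4' hydroxyl of F3 would be acylated selectively with acid 21 (trifluoroacetic anhydride, toluene, rt) to benzyl 4-{[2-(benzyloxy)-4-methoxy-6-pentylbenzoyl]oxy}-2-hydroxy-6-propylbenzoate F4.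
   - Methylation of the chelated C2' hydroxyl of F4 (MeI, K2CO3, acetone, reflux) rejoins the route at 23.

2. Step 2. Conjugate addition of the malonate enolate, or of the product enolate, to the enone can lead to oligomers of this Nazarov-type β-keto ester during acylation and again during diazo transfer. The fallback avoids the enolisable β-keto ester altogether by forming the C–C bond at the aldehyde oxidation level with the diazo group already in place. It sets out from acid chloride 2 and returns at diazo keto ester 6.
   - Compound 2 would be reduced with LiAlH(OtBu)3 (THF, −78 °C) to 2-methylidenepentanal F5.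
   - Benzyl diazoacetate would be added in a DBU-catalysed aldol-type reaction (MeCN, rt) to give benzyl 2-diazo-3-hydroxy-4-methylideneheptanoate F6 (racemic).
   - Oxidation of the allylic alcohol with 2-iodoxybenzoic acid in DMSO at rt would deliver 6.

3. Step 10. Acylation by the doubly ortho-substituted acid may be slow, so that trifluoroacetylation of the phenol and acid-induced loss of the benzyl ether take over. The fallback changes the acyl donor to a benzodioxinone, which needs no ring A protecting group. It sets out from aldehyde 19 and returns at target 24.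
   - Compound 19 would be oxidised (NaClO2, NaH2PO4, 2-methyl-2-butene, t-BuOH/H2O) to 2-hydroxy-4-methoxy-6-pentylbenzoic acid F7.
   - F7 would be condensed with acetone (trifluoroacetic anhydride, CF3CO2H, rt) to 7-methoxy-2,2-dimethyl-5-pentyl-4H-1,3-benzodioxin-4-one F8.
   - The sodium phenoxide of 15 (NaH, THF, 0 °C → rt) would open F8 with loss of acetone to benzyl 4-[(2-hydroxy-4-methoxy-6-pentylbenzoyl)oxy]-2-methoxy-6-propylbenzoate F9.
   - Hydrogenolysis of the single benzyl ester of F9 (H2, Pd/C, EtOAc) would give 24.

**Further compounds**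

F1 | step 5 | benzyl (E)-hex-2-enoate | CCC/C=C/C(=O)OCc1ccccc1
F2 | step 5 | benzyl 2,4-dioxo-6-propylcyclohexane-1-carboxylate (racemic) | CCCC1CC(=O)CC(=O)C1C(=O)OCc1ccccc1
F3 | step 5 | benzyl 2,4-dihydroxy-6-propylbenzoate | CCCc1cc(O)cc(O)c1C(=O)OCc1ccccc1
F4 | step 5 | benzyl 4-{[2-(benzyloxy)-4-methoxy-6-pentylbenzoyl]oxy}-2-hydroxy-6-propylbenzoate | CCCCCc1cc(OC)cc(OCc2ccccc2)c1C(=O)Oc1cc(CCC)c(C(=O)OCc2ccccc2)c(O)c1
F5 | step 2 | 2-methylidenepentanal | C=C(CCC)C=O
F6 | step 2 | benzyl 2-diazo-3-hydroxy-4-methylideneheptanoate (racemic) | C=C(CCC)C(O)C(=[N+]=[N-])C(=O)OCc1ccccc1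
F7 | step 10 | 2-hydroxy-4-methoxy-6-pentylbenzoic acid | CCCCCc1cc(OC)cc(O)c1C(=O)O
F8 | step 10 | 7-methoxy-2,2-dimethyl-5-pentyl-4H-1,3-benzodioxin-4-one | CCCCCc1cc(OC)cc2OC(C)(C)OC(=O)c12
F9 | step 10 | benzyl 4-[(2-hydroxy-4-methoxy-6-pentylbenzoyl)oxy]-2-methoxy-6-propylbenzoate | CCCCCc1cc(OC)cc(O)c1C(=O)Oc1cc(CCC)c(C(=O)OCc2ccccc2)c(OC)c1
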